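**Retrosynthetic overview**
1. The target is a (2R,5R,9R,10R,13S)-labda-7,14-diene: the C2 senecioate is put on last, and the C13 carbinol is made by forming C12–C13 in a lithiation–borylation of a C12 pinacol boronate grown from a C9 ester (C11).
2. The strategy rests on ring B as a cyclohexene retron inside the trans-fused A/B decalin, with contiguous stereocentres C5, C10 (quaternary, carrying C20) and C9 flanking the C5–C10 and C8–C9 bonds.
3. Both bonds are cut in an intramolecular Diels–Alder reaction of an open-chain 2-silyloxydiene/E-enoate whose only stereocentre is C2; rings A and B form together in that one step.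
4. The triene comes from (S)-epichlorohydrin (C1–C3), trimethylsilylacetylene (C9, C10), prenyl chloride (C4–C6, C18, C19) and (E)-1-bromopropene (C7, C8, C17).
5. After the cycloaddition, Saegusa–Ito oxidation, Luche reduction and ionic deoxygenation turn the C6 enol ether into C7=C8/C6H2 while C9 still carries the ester.

Key step: step 12

Remark: atom labels C1–C20 follow labdane numbering (C11 on C9, C17 on C8, C18/C19 on C4, C20 on C10); the lithiation–borylation in step 21 is assumed to take the usual course for lithiated secondary carbamates and pinacol boronates (lithiation and borylation with retention, 1,2-migration with inversion).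

**Route**

Step 1
Reactants: 1 (S)-epichlorohydrin; 2 trimethylsilylacetylene
Product: 4 (S)-1-chloro-5-(trimethylsilyl)pent-4-yn-2-ol, via lithium (trimethylsilyl)acetylide 3 (not isolated)
Conditions: 2, n-BuLi, THF, −78 °C; BF3·OEt2, then 1, −78 °C
Reagents that add atoms: none
Why: BF3-promoted alkynylation of an epoxide, in which the acetylide opens the oxirane at its unsubstituted carbon faster than it displaces chloride, so the stereocentre (later C2) is not touched.

Step 2
Reactants: 4 (S)-1-chloro-5-(trimethylsilyl)pent-4-yn-2-ol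
Product: 5 (S)-trimethyl[3-(oxiran-2-yl)prop-1-yn-1-yl]silane
Conditions: NaH, THF, 0 °C → rt
Reagents that add atoms: none
Why: Intramolecular Williamson etherification of the chlorohydrin alkoxide moves the epoxide to the other terminus without breaking the C–O bond at the stereocentre, and the aprotic base leaves the alkynylsilane intact.

Step 3
Reactants: 5 (S)-trimethyl[3-(oxiran-2-yl)prop-1-yn-1-yl]silane; 6 prenyl chloride
Product: 8 (4R)-6,6-dimethyl-1-(trimethylsilyl)oct-7-en-1-yn-4-ol, via prenylmagnesium chloride 7 (not isolated)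
Conditions: 6, Mg, THF, 0 °C; then 5, THF, −20 → 0 °C
Reagents that add atoms: none
Why: Allylic Grignard reagents open epoxides by SE2' attack through their γ-carbon, so the tertiary prenyl terminus bonds to the unsubstituted oxirane carbon and gives the quaternary C4 with its vinyl group (C5, C6) while the carbinol centre is untouched.

Step 4
Reactants: 8 (4R)-6,6-dimethyl-1-(trimethylsilyl)oct-7-en-1-yn-4-ol
Product: 9 tert-butyl{[(4R)-6,6-dimethyl-1-(trimethylsilyl)oct-7-en-1-yn-4-yl]oxy}dimethylsilane
Conditions: TBSCl, imidazole, DMF, rt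
Reagents that add atoms: tert-butyldimethylsilyl chloride, CC(C)(C)[Si](C)(C)Cl
Why: Standard imidazole-mediated silylation of an unhindered secondary alcohol protects the future C2 oxygen for the organometallic and thermal steps ahead.

Step 5
Reactants: 9 tert-butyl{[(4R)-6,6-dimethyl-1-(trimethylsilyl)oct-7-en-1-yn-4-yl]oxy}dimethylsilane
Product: 10 tert-butyl{[(4S)-6,6-dimethyloct-7-en-1-yn-4-yl]oxy}dimethylsilane
Conditions: K2CO3, MeOH, rt
Reagents that add atoms: none
Why: Base-catalysed methanolysis cleaves the alkynyl C–Si bond selectively over the secondary O–Si ether and frees the terminal alkyne (the descriptor changes only through the priority rules).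

Step 6
Reactants: 10 tert-butyl{[(4S)-6,6-dimethyloct-7-en-1-yn-4-yl]oxy}dimethylsilane
Product: 12 methyl (2E,5S)-5-[(tert-butyldimethylsilyl)oxy]-3,7,7-trimethylnona-2,8-dienoate, via E-alkenyl(dimethyl)alane 11 (not isolated)
Conditions: Me3Al, Cp2ZrCl2 (cat.), CH2Cl2, 0 °C → rt; then ClCO2Me, 0 °C → rt
Reagents that add atoms: trimethylaluminium, C[Al](C)C; methyl chloroformate, COC(=O)Cl
Why: Negishi carboalumination adds methyl (C20) and aluminium syn across the terminal alkyne with methyl on the internal carbon, and acylation of the alkenylalane with retention gives the E-enoate (ester trans to the tether), the hindered unactivated vinyl group reacting far more slowly.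

Step 7
Reactants: 12 methyl (2E,5S)-5-[(tert-butyldimethylsilyl)oxy]-3,7,7-trimethylnona-2,8-dienoate
Product: 14 methyl (2E,5R)-5-[(tert-butyldimethylsilyl)oxy]-9-hydroxy-3,7,7-trimethylnon-2-enoate, via B-alkyl-9-borabicyclo[3.3.1]nonane 13 (not isolated)
Conditions: 9-BBN, THF, 0 °C → rt; then 30% H2O2, aq. NaOAc, 0 °C → rt
Reagents that add atoms: hydrogen peroxide, OO
Why: Hydroboration–oxidation with 9-BBN is anti-Markovnikov and selective for the monosubstituted vinyl group over the trisubstituted enoate, and buffered peroxide gives the primary C6 alcohol without ester hydrolysis.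

Step 8
Reactants: 14 methyl (2E,5R)-5-[(tert-butyldimethylsilyl)oxy]-9-hydroxy-3,7,7-trimethylnon-2-enoate
Product: 15 methyl (2E,5R)-5-[(tert-butyldimethylsilyl)oxy]-3,7,7-trimethyl-9-oxonon-2-enoate
Conditions: Dess–Martin periodinane, NaHCO3, CH2Cl2, 0 °C → rt
Reagents that add atoms: none
Why: Dess–Martin oxidation takes the primary alcohol to the aldehyde under buffered, non-epimerising conditions that leave the silyl ether and the enoate alone.

Step 9
Reactants: 15 methyl (2E,5R)-5-[(tert-butyldimethylsilyl)oxy]-3,7,7-trimethyl-9-oxonon-2-enoate; 16 (E)-1-bromoprop-1-ene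
Product: 18 methyl (2E,5R,10E)-5-[(tert-butyldimethylsilyl)oxy]-9-hydroxy-3,7,7-trimethyldodeca-2,10-dienoate (both C9 epimers), via (E)-prop-1-enyllithium 17 (not isolated)
Conditions: 16, t-BuLi (2 equiv), Et2O, −78 °C; then 15, Et2O, −78 °C
Reagents that add atoms: none
Why: Bromine–lithium exchange proceeds with retention to the E-propenyllithium, which adds 1,2 to the aldehyde much faster than to the β,β-disubstituted enoate at −78 °C; the new carbinol centre is uncontrolled and is erased in step 10.

Step 10
Reactants: 18 methyl (2E,5R,10E)-5-[(tert-butyldimethylsilyl)oxy]-9-hydroxy-3,7,7-trimethyldodeca-2,10-dienoate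
Product: 19 methyl (2E,5R,10E)-5-[(tert-butyldimethylsilyl)oxy]-3,7,7-trimethyl-9-oxododeca-2,10-dienoate
Conditions: Dess–Martin periodinane, NaHCO3, CH2Cl2, rt
Reagents that add atoms: none
Why: Dess–Martin oxidation of the secondary allylic alcohol gives the E-propenyl ketone (C6 carbonyl) without moving either double bond.

Step 11
Reactants: 19 methyl (2E,5R,10E)-5-[(tert-butyldimethylsilyl)oxy]-3,7,7-trimethyl-9-oxododeca-2,10-dienoate
Product: 20 methyl (2E,5S,8Z,10E)-5,9-bis[(tert-butyldimethylsilyl)oxy]-3,7,7-trimethyldodeca-2,8,10-trienoate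
Conditions: TBSOTf, Et3N, CH2Cl2, −78 → 0 °C; filtration through Et3N-deactivated silica, used at once
Reagents that add atoms: tert-butyldimethylsilyl triflate, CC(C)(C)[Si](C)(C)OS(=O)(=O)C(F)(F)F
Why: Soft enolisation (O-silylation, then deprotonation at the α'-methylene C5) gives the cross-conjugated 2-silyloxydiene, and the Z enol ether is favoured because the other geometry forces the quaternary C4 against the propenyl group (A(1,3) strain), which also places the tether on the outside of the diene.

Step 12
Reactants: 20 methyl (2E,5S,8Z,10E)-5,9-bis[(tert-butyldimethylsilyl)oxy]-3,7,7-trimethyldodeca-2,8,10-trienoate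
Product: 21 trans-fused adduct, methyl 4,7-bis[(tert-butyldimethylsilyl)oxy]-2,5,5,8a-tetramethyl-1,2,4a,5,6,7,8,8a-octahydronaphthalene-1-carboxylate (C6=C7 silyl enol ether; C9 ester and C8 methyl cis to the C20 methyl; H5 and the C2 silyloxy group trans to C20)
Conditions: PhMe (0.01 M), BHT, Et3N (trace), sealed tube, 190 °C
Reagents that add atoms: none
Why: The step is a concerted, asynchronous thermal [4+2], the intramolecular Diels–Alder reaction of a 1,7,9-decatriene with a 2-silyloxydiene and a terminal enoate (a known reaction type); the C6 silyloxy group and the C8 methyl raise the diene coefficient at C5, which bonds to the enoate β-carbon C10, and the quaternary C4 compresses the tether and removes any allylic hydrogen that could undergo a 1,5-shift. Ring B closes as the new cyclohexene that holds both new bonds (C5–C10, C8–C9), and ring A closes through the C1–C4 tether folded as a chair. At C9 and C10, suprafacial addition to the E-enoate keeps the ester cis to the C20 methyl, and at C8 the E-propenyl terminus places C17 cis to the endo ester (this centre is erased in step 13). At C5, the endo transition state (ester under the diene, tether anti) should give the trans ring fusion. The absolute sense comes from C2, whose silyloxy group stays equatorial in the chair tether because the axial position would be syn-diaxial to C20 and to one C4 methyl. The step therefore needs endo/exo and π-facial selectivity (regiochemistry is fixed by the tether), the first resting on the endo preference of the ester and the second on the C2 stereocentre.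

Step 13
Reactants: 21 trans-fused silyl enol ether adduct
Product: 22 methyl 7-[(tert-butyldimethylsilyl)oxy]-2,5,5,8a-tetramethyl-4-oxo-1,4,4a,5,6,7,8,8a-octahydronaphthalene-1-carboxylate (7-en-6-one; configuration at C2, C5, C9, C10 unchanged)
Conditions: Pd(OAc)2 (1.1 equiv), MeCN, rt → 40 °C
Reagents that add atoms: none
Why: Saegusa–Ito oxidation, in which the enol ether is palladated at C7 on the face away from the C20 and C17 methyls and syn β-hydride elimination of H8 gives the C7=C8 enone and zerovalent palladium; the neutral medium leaves the acidic C9–H (α to the ester, γ to the enone) and C5 untouched.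

Step 14
Reactants: 22 7-en-6-one ester
Product: 23 methyl 7-[(tert-butyldimethylsilyl)oxy]-4-hydroxy-2,5,5,8a-tetramethyl-1,4,4a,5,6,7,8,8a-octahydronaphthalene-1-carboxylate (axial C6 hydroxyl, cis to C20)
Conditions: NaBH4, CeCl3·7H2O, MeOH, −78 → −20 °C
Reagents that add atoms: none
Why: Luche reduction is 1,2-selective and spares the ester, hydride arriving on the face opposite the axial C20 and C4 methyls to give the axial allylic alcohol (a centre removed in step 15), and the low temperature avoids enolisation at C9.

Step 15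
Reactants: 23 C6 allylic alcohol
Product: 24 methyl 7-[(tert-butyldimethylsilyl)oxy]-2,5,5,8a-tetramethyl-1,4,4a,5,6,7,8,8a-octahydronaphthalene-1-carboxylate (C7=C8, C6H2)
Conditions: Et3SiH, BF3·OEt2, CH2Cl2, −78 → −40 °C
Reagents that add atoms: none
Why: Ionic deoxygenation, in which the axial allylic hydroxyl ionises to the C6–C7–C8 allyl cation and the silane delivers hydride to the secondary terminus C6 (as in mixed-hydride reductions of 3-hydroxy-4-ene systems), keeping the trisubstituted C7=C8 bond; the aprotic Lewis acid at low temperature does not protonate the alkene or cleave the silyl ether.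

Step 16
Reactants: 24 C7=C8 methyl ester
Product: 25 [7-[(tert-butyldimethylsilyl)oxy]-2,5,5,8a-tetramethyl-1,4,4a,5,6,7,8,8a-octahydronaphthalen-1-yl]methanol (C11 primary alcohol)
Conditions: LiAlH4, Et2O, 0 °C
Reagents that add atoms: none
Why: Hydride reduction of the ester to the primary alcohol does not touch the isolated alkene, the silyl ether or the C9 stereocentre.

Step 17
Reactants: 25 C11 primary alcohol
Product: 26 the corresponding C11 aldehyde (C9–CHO)
Conditions: Dess–Martin periodinane, NaHCO3, CH2Cl2, 0 °C; used crude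
Reagents that add atoms: none
Why: Buffered Dess–Martin oxidation gives the β,γ-unsaturated aldehyde under conditions too mild to epimerise C9 or move the C7=C8 bond into conjugation.

Step 18
Reactants: 26 C11 aldehyde
Product: 27 the C9 vinyl compound (C11=C12)
Conditions: Ph3PCH3Br, KHMDS, THF, 0 °C; then 26, −78 → 0 °C
Reagents that add atoms: methyltriphenylphosphonium bromide, C[P+](c1ccccc1)(c1ccccc1)c1ccccc1.[Br-]
Why: Wittig methylenation with the salt-free ylide adds C12; addition at −78 °C should outrun enolisation of the hindered aldehyde, so C9 keeps its configuration.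

Step 19
Reactants: 27 C9 vinyl compound
Product: 28 the C12 pinacol boronate (C9–CH2CH2–Bpin)
Conditions: HBpin, [Ir(cod)Cl]2 (cat.), dppm (cat.), CH2Cl2, rt
Reagents that add atoms: pinacolborane, CC1(C)OBOC1(C)C
Why: Iridium-catalysed hydroboration with pinacolborane is terminal-selective for monosubstituted alkenes and leaves the trisubstituted C7=C8 bond alone.

Step 20
Reactants: 29 (R)-but-3-en-2-ol
Product: 30 (R)-but-3-en-2-yl N,N-diisopropylcarbamate
Conditions: iPr2NCOCl, Et3N, CH2Cl2, reflux
Reagents that add atoms: N,N-diisopropylcarbamoyl chloride, CC(C)N(C(C)C)C(Cl)=O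
Why: O-Carbamoylation installs the directing and leaving group for lithiation–borylation without touching the stereocentre.

Step 21
Reactants: 28 C12 pinacol boronate; 30 (R)-but-3-en-2-yl N,N-diisopropylcarbamate
Product: 34 the C13 tertiary allylic alcohol with the C2 silyl ether (13S), via lithiated carbamate 31 (not isolated), via boronate complex 32 (not isolated), via tertiary allylic boronic ester 33 (not isolated)
Conditions: 30, s-BuLi, TMEDA, Et2O, −78 °C; then 28, −78 °C → rt; then NaOH, H2O2, THF, 0 °C
Reagents that add atoms: hydrogen peroxide, OO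
Why: Lithiation–borylation, in which α-deprotonation gives a chelated, configurationally stable carbanion that is borylated at the α-carbon with retention, a stereospecific 1,2-metallate rearrangement with inversion expels the carbamate and forms C12–C13, and oxidation with retention gives the tertiary alcohol, so the (R)-carbamate should deliver 13S.

Step 22
Reactants: 34 C13 tertiary alcohol with the C2 silyl ether
Product: 35 (2R,5R,9R,10R,13S)-labda-7,14-diene-2,13-diol
Conditions: TBAF, THF, rt → 40 °C
Reagents that add atoms: none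
Why: Fluoride-mediated desilylation frees the secondary C2 alcohol without affecting the tertiary allylic alcohol or the alkenes.

Step 23
Reactants: 35 (2R,5R,9R,10R,13S)-labda-7,14-diene-2,13-diol
Product: 36 CNP0252389.1, the C2 3-methylbut-2-enoate of diol 35
Conditions: 3-methylbut-2-enoyl chloride, pyridine, DMAP (cat.), CH2Cl2, 0 °C → rt
Reagents that add atoms: 3-methylbut-2-enoyl chloride, CC(C)=CC(Cl)=O
Why: Acylation is selective for the equatorial secondary C2 hydroxyl over the tertiary C13 hydroxyl, and the weak base avoids deconjugation of the senecioyl group.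

**Compound list**
1 | (S)-epichlorohydrin | ClC[C@@H]1CO1 | starting material
2 | trimethylsilylacetylene | C#C[Si](C)(C)C | starting material
3 | lithium (trimethylsilyl)acetylide | [Li]C#C[Si](C)(C)C | intermediate
4 | (S)-1-chloro-5-(trimethylsilyl)pent-4-yn-2-ol | ClC[C@@H](O)CC#C[Si](C)(C)C | intermediate
5 | (S)-trimethyl[3-(oxiran-2-yl)prop-1-yn-1-yl]silane | C[Si](C)(C)C#CC[C@H]1CO1 | intermediate
6 | prenyl chloride (1-chloro-3-methylbut-2-ene) | CC(C)=CCCl | starting material
7 | prenylmagnesium chloride | CC(C)=CC[Mg]Cl | intermediate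
8 | (4R)-6,6-dimethyl-1-(trimethylsilyl)oct-7-en-1-yn-4-ol | C=CC(C)(C)C[C@@H](O)CC#C[Si](C)(C)C | intermediate
9 | tert-butyl{[(4R)-6,6-dimethyl-1-(trimethylsilyl)oct-7-en-1-yn-4-yl]oxy}dimethylsilane | C=CC(C)(C)C[C@@H](O[Si](C)(C)C(C)(C)C)CC#C[Si](C)(C)C | intermediate
10 | tert-butyl{[(4S)-6,6-dimethyloct-7-en-1-yn-4-yl]oxy}dimethylsilane | C=CC(C)(C)C[C@@H](O[Si](C)(C)C(C)(C)C)CC#C | intermediate
11 | E-alkenyl(dimethyl)alane from methylalumination of 10 (Al cis to the new methyl) | C[Al](C)/C=C(\C)C[C@H](O[Si](C)(C)C(C)(C)C)CC(C)(C)C=C | intermediate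
12 | methyl (2E,5S)-5-[(tert-butyldimethylsilyl)oxy]-3,7,7-trimethylnona-2,8-dienoate | COC(=O)/C=C(\C)C[C@H](O[Si](C)(C)C(C)(C)C)CC(C)(C)C=C | intermediate
13 | methyl (2E,5R)-9-(9-borabicyclo[3.3.1]nonan-9-yl)-5-[(tert-butyldimethylsilyl)oxy]-3,7,7-trimethylnon-2-enoate | COC(=O)/C=C(\C)C[C@H](O[Si](C)(C)C(C)(C)C)CC(C)(C)CCB1C2CCCC1CCC2 | intermediate
14 | methyl (2E,5R)-5-[(tert-butyldimethylsilyl)oxy]-9-hydroxy-3,7,7-trimethylnon-2-enoate | COC(=O)/C=C(\C)C[C@H](O[Si](C)(C)C(C)(C)C)CC(C)(C)CCO | intermediate
15 | methyl (2E,5R)-5-[(tert-butyldimethylsilyl)oxy]-3,7,7-trimethyl-9-oxonon-2-enoate | COC(=O)/C=C(\C)C[C@H](O[Si](C)(C)C(C)(C)C)CC(C)(C)CC=O | intermediate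
16 | (E)-1-bromoprop-1-ene | C/C=C/Br | starting material
17 | (E)-prop-1-enyllithium | C/C=C/[Li] | intermediate
18 | methyl (2E,5R,10E)-5-[(tert-butyldimethylsilyl)oxy]-9-hydroxy-3,7,7-trimethyldodeca-2,10-dienoate, both C9 epimers | COC(=O)/C=C(\C)C[C@H](O[Si](C)(C)C(C)(C)C)CC(C)(C)CC(O)/C=C/C | intermediate
19 | methyl (2E,5R,10E)-5-[(tert-butyldimethylsilyl)oxy]-3,7,7-trimethyl-9-oxododeca-2,10-dienoate | COC(=O)/C=C(\C)C[C@H](O[Si](C)(C)C(C)(C)C)CC(C)(C)CC(=O)/C=C/C | intermediate
20 | methyl (2E,5S,8Z,10E)-5,9-bis[(tert-butyldimethylsilyl)oxy]-3,7,7-trimethyldodeca-2,8,10-trienoate | COC(=O)/C=C(\C)C[C@H](O[Si](C)(C)C(C)(C)C)CC(C)(C)/C=C(O[Si](C)(C)C(C)(C)C)/C=C/C | intermediate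
21 | methyl 4,7-bis[(tert-butyldimethylsilyl)oxy]-2,5,5,8a-tetramethyl-1,2,4a,5,6,7,8,8a-octahydronaphthalene-1-carboxylate; trans-fused, C9 ester and C8 methyl cis to C20, C2 silyloxy trans to C20 | COC(=O)[C@@H]1[C@H](C)C=C(O[Si](C)(C)C(C)(C)C)[C@@H]2C(C)(C)C[C@@H](O[Si](C)(C)C(C)(C)C)C[C@@]12C | intermediate
22 | methyl 7-[(tert-butyldimethylsilyl)oxy]-2,5,5,8a-tetramethyl-4-oxo-1,4,4a,5,6,7,8,8a-octahydronaphthalene-1-carboxylate; trans-fused 7-en-6-one, C9 ester cis to C20 | COC(=O)[C@@H]1C(C)=CC(=O)[C@@H]2C(C)(C)C[C@@H](O[Si](C)(C)C(C)(C)C)C[C@@]12C | intermediate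
23 | methyl 7-[(tert-butyldimethylsilyl)oxy]-4-hydroxy-2,5,5,8a-tetramethyl-1,4,4a,5,6,7,8,8a-octahydronaphthalene-1-carboxylate; C6 hydroxyl axial, cis to C20 | COC(=O)[C@@H]1C(C)=C[C@H](O)[C@@H]2C(C)(C)C[C@@H](O[Si](C)(C)C(C)(C)C)C[C@@]12C | intermediate
24 | methyl 7-[(tert-butyldimethylsilyl)oxy]-2,5,5,8a-tetramethyl-1,4,4a,5,6,7,8,8a-octahydronaphthalene-1-carboxylate; C7=C8, trans-fused, C9 ester cis to C20 | COC(=O)[C@@H]1C(C)=CC[C@@H]2C(C)(C)C[C@@H](O[Si](C)(C)C(C)(C)C)C[C@@]12C | intermediate
25 | [7-[(tert-butyldimethylsilyl)oxy]-2,5,5,8a-tetramethyl-1,4,4a,5,6,7,8,8a-octahydronaphthalen-1-yl]methanol (C11 alcohol, same configuration) | OC[C@@H]1C(C)=CC[C@@H]2C(C)(C)C[C@@H](O[Si](C)(C)C(C)(C)C)C[C@@]12C | intermediate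
26 | C11 aldehyde of 25 (C9–CHO) | O=C[C@@H]1C(C)=CC[C@@H]2C(C)(C)C[C@@H](O[Si](C)(C)C(C)(C)C)C[C@@]12C | intermediate
27 | C9 vinyl compound (C11=C12), C2 silyl ether | C=C[C@@H]1C(C)=CC[C@@H]2C(C)(C)C[C@@H](O[Si](C)(C)C(C)(C)C)C[C@@]12C | intermediate
28 | C12 pinacol boronate (C9–CH2CH2–Bpin), C2 silyl ether | CC1(C)OB(CC[C@@H]2C(C)=CC[C@@H]3C(C)(C)C[C@@H](O[Si](C)(C)C(C)(C)C)C[C@@]23C)OC1(C)C | intermediate
29 | (R)-but-3-en-2-ol | C=C[C@@H](C)O | starting material
30 | (R)-but-3-en-2-yl N,N-diisopropylcarbamate | C=C[C@@H](C)OC(=O)N(C(C)C)C(C)C | intermediate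
31 | α-lithiated carbamate from 30 (lithium in place of H, retention) | C=C[C@@]([Li])(C)OC(=O)N(C(C)C)C(C)C | intermediate
32 | lithium boronate complex of 31 and 28 | [Li+].C=C[C@@]([B-]1(CC[C@@H]2C(C)=CC[C@@H]3C(C)(C)C[C@@H](O[Si](C)(C)C(C)(C)C)C[C@@]23C)OC(C)(C)C(C)(C)O1)(C)OC(=O)N(C(C)C)C(C)C | intermediate
33 | tertiary allylic pinacol boronic ester at C13 | C=C[C@](B1OC(C)(C)C(C)(C)O1)(C)CC[C@@H]2C(C)=CC[C@@H]3C(C)(C)C[C@@H](O[Si](C)(C)C(C)(C)C)C[C@@]23C | intermediate
34 | (13S)-2-[(tert-butyldimethylsilyl)oxy]labda-7,14-dien-13-ol | C=C[C@@](C)(O)CC[C@@H]1C(C)=CC[C@@H]2C(C)(C)C[C@@H](O[Si](C)(C)C(C)(C)C)C[C@@]12C | intermediate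
35 | (2R,5R,9R,10R,13S)-labda-7,14-diene-2,13-diol | C=C[C@@](C)(O)CC[C@@H]1C(C)=CC[C@@H]2C(C)(C)C[C@@H](O)C[C@@]12C | intermediate
36 | CNP0252389.1, (2R,5R,9R,10R,13S)-13-hydroxylabda-7,14-dien-2-yl 3-methylbut-2-enoate | C=C[C@@](C)(O)CC[C@@H]1C(C)=CC[C@@H]2C(C)(C)C[C@@H](OC(=O)C=C(C)C)C[C@@]12C | target

**Step count**
Total: 23 steps. Longest linear sequence: 22 steps (steps 1–19 and 21–23 from compound 1; step 20 is a one-step side branch).

**Steps most likely to fail**

Step 12 (cycloaddition). The dienophile carbon C10 is fully substituted, so ring closure may be slow enough for the dienol ether to degrade, and endo selectivity may erode toward cis-fused material. The fallback forms the same two bonds stepwise, by an anionic double Michael reaction. It sets out from ketone 19: LiHMDS (THF, −78 → 0 °C) generates the C5 enolate, which adds to the enoate at C10, and the resulting ester enolate closes ring B by adding to the enone at C8. Brief equilibration with NaOMe in MeOH then settles C5 (trans fusion) and C9 (equatorial ester) under thermodynamic control and should give the saturated trans-fused keto ester F1. Dehydrogenation of F1 with IBX (DMSO, 70 °C) can only run toward C7–C8, because C4 and C10 are quaternary, and comes back to the route at enone 22.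

Step 15 (deoxygenation). The allyl cation may capture hydride at the tertiary terminus C8, or lose the C9 proton to give a conjugated dienoate. The fallback replaces the free cation by a palladium-bound allyl unit. It sets out from allylic alcohol 23, which is acetylated (Ac2O, DMAP, pyridine) to the allylic acetate F2. Treatment with Pd(PPh3)4 and NaBH4 in THF should ionise the axial acetate from the open face anti to it, and hydride is then transferred to the less substituted terminus C6. The ester is not reduced, and the sequence comes back to the route at ester 24.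

Step 21 (lithiation–borylation). Borylation at the γ-terminus of the lithiated allyl carbamate, a 1,3-boron shift in the tertiary allylic boronate, or partial loss of configuration would each erode the C13 centre. The fallback sets C13 by a reagent-controlled epoxidation and sets out from vinyl compound 27. Hydroboration with 9-BBN gives the B-alkylborane F3, and B-alkyl Suzuki–Miyaura coupling with known (E)-3-iodobut-2-en-1-ol (Pd(dppf)Cl2, AsPh3, Cs2CO3, DMF/THF/H2O) forms C12–C13 and gives the E-allylic alcohol F4. Sharpless asymmetric epoxidation of F4 (L-(+)-diethyl tartrate, Ti(OiPr)4, t-BuOOH, CH2Cl2, −20 °C) should give the (13S,14S)-epoxy alcohol F5. I2, PPh3 and imidazole convert F5 into the epoxy iodide F6, and zinc in AcOH/EtOH opens F6 reductively to the tertiary allylic alcohol with its vinyl group, coming back to the route at compound 34.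

**Further compounds**
F1 | step 12 | methyl 7-[(tert-butyldimethylsilyl)oxy]-2,5,5,8a-tetramethyl-4-oxodecahydronaphthalene-1-carboxylate; trans-fused, C9 ester and C8 methyl equatorial | COC(=O)[C@@H]1[C@@H](C)CC(=O)[C@@H]2C(C)(C)C[C@@H](O[Si](C)(C)C(C)(C)C)C[C@@]12C
F2 | step 15 | C6 acetate of allylic alcohol 23 | COC(=O)[C@@H]1C(C)=C[C@H](OC(C)=O)[C@@H]2C(C)(C)C[C@@H](O[Si](C)(C)C(C)(C)C)C[C@@]12C
F3 | step 21 | B-alkyl-9-borabicyclo[3.3.1]nonane from 27 (boron on C12) | B1(CC[C@@H]2C(C)=CC[C@@H]3C(C)(C)C[C@@H](O[Si](C)(C)C(C)(C)C)C[C@@]23C)C4CCCC1CCC4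
F4 | step 21 | (13E)-2-[(tert-butyldimethylsilyl)oxy]labda-7,13-dien-15-ol | OC/C=C(\C)CC[C@@H]1C(C)=CC[C@@H]2C(C)(C)C[C@@H](O[Si](C)(C)C(C)(C)C)C[C@@]12C
F5 | step 21 | (13S,14S)-13,14-epoxy-2-[(tert-butyldimethylsilyl)oxy]labd-7-en-15-ol | OC[C@@H]1O[C@@]1(C)CC[C@@H]2C(C)=CC[C@@H]3C(C)(C)C[C@@H](O[Si](C)(C)C(C)(C)C)C[C@@]23C
F6 | step 21 | (13S,14R)-13,14-epoxy-15-iodo-2-[(tert-butyldimethylsilyl)oxy]labd-7-ene | IC[C@@H]1O[C@@]1(C)CC[C@@H]2C(C)=CC[C@@H]3C(C)(C)C[C@@H](O[Si](C)(C)C(C)(C)C)C[C@@]23C
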